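**Assumptions:** The SMILES is taken as definitive (luteone hydrate, 5,7,2',4'-tetrahydroxy-6-(3-hydroxy-3-methylbutyl)isoflavone, C20H20O7). It has no stereocentre and is achiral, so no enantiocontrol is needed. The only stereo-element in the route is the E-alkene of compound 3, which step 2 removes.

## Retrosynthetic overview

1. The usual plan (3-iodochromone Suzuki coupling, then C-6 prenylation or alkynylation and hydration) is avoided. Instead, the two C–CH3 bonds of the carbinol are disconnected last.
2. Key step: exhaustive methylation of a 6,7-fused dihydrocoumarin lactone on the fully unprotected polyphenolic isoflavone. The acid-labile tertiary alcohol is therefore made in the final operation.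
3. The lactone comes from global O-demethylation and lactonisation of a tetra-O-methyl isoflavone-6-propanoate. Robust methyl ethers can be used because no carbinol is present yet.
4. Ring C comes from a C1 annulation of a deoxybenzoin made by acylating a C2v-symmetric phenol (chain para to OH, flanked by two OMe). A 6- versus 8-isomer cannot form.
5. Ring order: rings A and B are purchased, ring C (γ-pyranone) closes in step 4, and a sacrificial δ-lactone closes in step 5 and opens in step 6.

## Route

**Step 1**
- Reactants: 1, 4-hydroxy-2,6-dimethoxybenzaldehyde; 2, methyl (triphenylphosphoranylidene)acetate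
- Product: 3, methyl (E)-3-(4-hydroxy-2,6-dimethoxyphenyl)acrylate
- Conditions: 2 (1.3 equiv), PhMe, 110 °C, 16 h
- Reagents that add atoms: methyl (triphenylphosphoranylidene)acetate, COC(=O)C=P(c1ccccc1)(c1ccccc1)c1ccccc1
- Why: Wittig olefination with a stabilised ylide needs no added base, so the free para-phenol is tolerated; it is E-selective, but the geometry is erased in step 2.

**Step 2**
- Reactants: 3
- Product: 4, methyl 3-(4-hydroxy-2,6-dimethoxyphenyl)propanoate (C2v-symmetric aromatic core)
- Conditions: H2 (1 atm), 10% Pd/C, EtOAc–MeOH, rt
- Reagents that add atoms: none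
- Why: Catalytic hydrogenation of a cinnamate C=C; the arene, ester, phenol and aryl methyl ethers are inert under these conditions.

**Step 3**
- Reactants: 4; 5, 2,4-dimethoxyphenylacetic acid
- Product: 6, methyl 3-{3-[(2,4-dimethoxyphenyl)acetyl]-4-hydroxy-2,6-dimethoxyphenyl}propanoate (2-hydroxydeoxybenzoin)
- Conditions: 5 (1.3 equiv), BF3·OEt2 (neat), 80 °C, 2 h; then aq NaOAc
- Reagents that add atoms: 2,4-dimethoxyphenylacetic acid, COc1ccc(CC(=O)O)c(OC)c1
- Why: BF3-mediated Friedel–Crafts acylation (O-acylation/Fries manifold) occurs ortho to the only free OH; the para site is blocked and the two ortho sites are symmetry-equivalent, so one regioisomer forms, and its BF2 chelate stops a second acylation.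

**Step 4**
- Reactants: 6; 7, N,N-dimethylformamide dimethyl acetal
- Product: 8, methyl 3-[3-(2,4-dimethoxyphenyl)-5,7-dimethoxy-4-oxo-4H-chromen-6-yl]propanoate
- Conditions: 7 (3 equiv), PhMe, 100 °C, 4 h
- Reagents that add atoms: DMF dimethyl acetal, COC(OC)N(C)C (supplies the C-2 methine carbon)
- Why: Deoxybenzoin C1 annulation: the doubly activated CH2 forms the enaminone and the only free OH displaces Me2NH by addition–elimination, so the pyranone must close para to the chain (6-substituted); any ester hydrolysed in step 3 is re-methylated by this reagent.

**Step 5**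
- Reactants: 8
- Product: 9, 7-(2,4-dihydroxyphenyl)-5-hydroxy-3,4-dihydro-2H,6H-pyrano[3,2-g]chromene-2,6-dione (the linear δ-lactone joining the C-6 propanoyl chain to the 7-oxygen; 5-, 2'- and 4'-OH are free)
- Conditions: BBr3 (12 equiv), CH2Cl2, −78 °C → rt, 18 h; ice–H2O; then p-TsOH·H2O (10 mol %), 1,4-dioxane–PhMe, reflux (Dean–Stark)
- Reagents that add atoms: none
- Why: Lewis-acid aryl methyl ether and ester cleavage is followed by acid-catalysed lactonisation onto the non-chelated 7-OH, which is favoured kinetically and thermodynamically because the 5-OH···O=C4 hydrogen bond is kept; low-temperature BBr3 avoids Wessely–Moser scrambling.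

**Step 6 (key step)**
- Reactants: 9; 10, methylmagnesium bromide
- Product: 11, luteone hydrate (target), 3-(2,4-dihydroxyphenyl)-5,7-dihydroxy-6-(3-hydroxy-3-methylbutyl)-4H-chromen-4-one
- Conditions: MeMgBr (10 equiv), anhydrous CeCl3 (4 equiv), THF, −40 °C → rt; sat. aq NH4Cl (pH ≈ 6)
- Reagents that add atoms: methylmagnesium bromide, C[Mg]Br (two CH3 groups)
- Why: Double Grignard/organocerium addition to an aryl-ester lactone: the first three equivalents form the 5,2',4'-triphenoxide, which electronically deactivates chromone C-2 and C-4, so the lactone is the only strong electrophile; it opens to the 7-phenoxide and methyl ketone, Ce suppresses enolisation so the ketone takes the second methyl, and the buffered quench prevents cyclisation to the chroman; no stereocentre is created.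

## Compound list

| No. | Name | SMILES | Role |
|---|---|---|---|
| 1 | 4-hydroxy-2,6-dimethoxybenzaldehyde | O=Cc1c(OC)cc(O)cc1OC | starting material |
| 2 | methyl (triphenylphosphoranylidene)acetate | COC(=O)C=P(c1ccccc1)(c1ccccc1)c1ccccc1 | starting material |
| 3 | methyl (E)-3-(4-hydroxy-2,6-dimethoxyphenyl)acrylate | COC(=O)/C=C/c1c(OC)cc(O)cc1OC | intermediate |
| 4 | methyl 3-(4-hydroxy-2,6-dimethoxyphenyl)propanoate | COC(=O)CCc1c(OC)cc(O)cc1OC | intermediate |
| 5 | 2,4-dimethoxyphenylacetic acid | COc1ccc(CC(=O)O)c(OC)c1 | starting material |
| 6 | methyl 3-{3-[(2,4-dimethoxyphenyl)acetyl]-4-hydroxy-2,6-dimethoxyphenyl}propanoate | COC(=O)CCc1c(OC)cc(O)c(C(=O)Cc2ccc(OC)cc2OC)c1OC | intermediate |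
| 7 | N,N-dimethylformamide dimethyl acetal | COC(OC)N(C)C | starting material |
| 8 | methyl 3-[3-(2,4-dimethoxyphenyl)-5,7-dimethoxy-4-oxo-4H-chromen-6-yl]propanoate | COC(=O)CCc1c(OC)cc2occ(-c3ccc(OC)cc3OC)c(=O)c2c1OC | intermediate |
| 9 | 7-(2,4-dihydroxyphenyl)-5-hydroxy-3,4-dihydro-2H,6H-pyrano[3,2-g]chromene-2,6-dione | O=C1CCc2c(O)c3c(=O)c(-c4ccc(O)cc4O)coc3cc2O1 | intermediate |
| 10 | methylmagnesium bromide | C[Mg]Br | starting material |
| 11 | luteone hydrate (achiral) | CC(C)(O)CCc1c(O)cc2occ(-c3ccc(O)cc3O)c(=O)c2c1O | target |

## Step count

- Total steps: 6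
- Longest linear sequence: 6 (1 → 3 → 4 → 6 → 8 → 9 → 11)

## Steps most likely to fail

1. **Step 6.**
   - Risks: methyl attack on the chromone, insoluble polyphenoxide, or stalling at the methyl ketone through enolisation or ketene formation.
   - Fallback: keep carbanions away from the chromone entirely. Use an all-benzyl series with iodine in place of the propanoate on the symmetric phenol (4-iodo-3,5-bis(benzyloxy)phenol). After ring C is built, couple 2-methylbut-3-yn-2-ol by Sonogashira reaction. Finish with H2/Pd–C, which saturates the alkyne and removes all benzyl groups in one operation.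
2. **Step 3.**
   - Risks: self-condensation of the electron-rich arylacetic acid, the ester or derived acid acting as a competing acyl donor, or ortho-demethylation.
   - Fallback: change how the C3–aryl bond is made. Acetylate 4 (Ac2O, BF3·OEt2) and condense with 2,4-dimethoxybenzaldehyde to the chalcone. Then use a hypervalent-iodine oxidative 1,2-aryl migration (PhI(OAc)2, p-TsOH, MeOH–HC(OMe)3) followed by acid ring closure to reach 8.
3. **Step 5.**
   - Risks: incomplete cleavage of the hindered 7-OMe, ring scrambling if forced, or an incompletely lactonised polar product.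
   - Fallback: change the protecting-group logic. Carry all phenols as benzyl ethers and build ring C under neutral Pd conditions (6-substituted 3-iodochromone plus 2,4-bis(benzyloxy)phenylboronic acid). Deprotection then becomes hydrogenolysis, followed by the same lactonisation and methylation end-game.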